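**Plan**

- Retrosynthesis: the C9 isobutyrate and the C11=C13 methylene come off first. The C1=C10 double bond of the ten-membered carbocycle is then traced to an eleven-membered cyclic α-chloro sulfone with sulfur bridging C1 and C10, which contracts by Ramberg–Bäcklund loss of SO2.
- Feature that allows this: C1 is an olefinic CH next to the C2 methylene, and C10 carries only the C14 methyl and the C9 carbinol, so both can be sp3 carbons on one sulfur. The C9–O/C10–S pair is what thio-opening of a 9,10-epoxide gives, and S–C1 is a thiolate alkylation.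
- Further cuts: S–C1, S–C10, O8–C12 (γ-lactone), C8–C9 (alkenyl addition), C6–C7 (aldol), and the C4–C5 epoxide of a C1–C6 allylic alcohol.
- Forward order: C1–C6 epoxy aldehyde → aldol → C8 alkenylation → γ-lactone (first ring) → 9,10-epoxide and sulfur → eleven-membered thiacycle → contraction to the ten-membered ring → α-methylene, C9 ester, deprotection.
- Stereochemistry: C4/C5 from Sharpless epoxidation; C6/C7 from the oxazolidinone auxiliary; C8 from ligand-controlled alkenylzinc addition; C9 from Shi epoxidation (the thiol attacks C10, so C9 is retained); C1=C10 geometry from the key step.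

Key step: step 16

Remark: germacrane locants are used throughout (C1=C10 olefin with C14 on C10; C4–C5 epoxide with C15 on C4; C6 carbinol; C7–C8 lactone fusion with C11–C13; C9 ester carbinol). The target is (4S,5S,6S,7S,8R,9S,1(10)E).
Remark: chlorination in step 15 is assumed to occur at the less hindered C1 methylene; the C10 regioisomer would give the same olefin in step 16.

**Route**

Step 1
Reactants: 1 5-chloropent-1-yne
Product: 3 (E)-6-chloro-3-methylhex-2-en-1-ol, via (E)-alkenyldimethylalane 2 (not isolated)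
Conditions: Me3Al (2.5 equiv), Cp2ZrCl2 (0.2 equiv), CH2Cl2, 0 to 23 °C; then (CH2O)n, THF, 0 to 23 °C; aq. potassium sodium tartrate
Reagents that add atoms: trimethylaluminium C[Al](C)C; formaldehyde (from paraformaldehyde) C=O
Why: Zirconocene-catalysed methylalumination (Negishi carboalumination) adds CH3 and Al syn across the terminal alkyne with CH3 on the internal carbon, and hydroxymethylation of the alkenylalane with retention should give the E trisubstituted allylic alcohol (C4=C5, C15, C6) while the primary chloride stays untouched.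

Step 2
Reactants: 3 (E)-6-chloro-3-methylhex-2-en-1-ol
Product: 4 [(2S,3S)-3-(3-chloropropyl)-3-methyloxiran-2-yl]methanol
Conditions: Ti(OiPr)4 (0.1 equiv), L-(+)-diethyl tartrate (0.12 equiv), t-BuOOH, 4 Å molecular sieves, CH2Cl2, −20 °C
Reagents that add atoms: tert-butyl hydroperoxide CC(C)(C)OO
Why: Sharpless asymmetric epoxidation of an E trisubstituted primary allylic alcohol, in which the L-(+)-tartrate complex delivers oxygen to the face that gives the (2S,3S)-epoxide and so sets C4 and C5 of the target.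

Step 3
Reactants: 4 [(2S,3S)-3-(3-chloropropyl)-3-methyloxiran-2-yl]methanol
Product: 5 (2R,3S)-3-(3-chloropropyl)-3-methyloxirane-2-carbaldehyde
Conditions: Dess–Martin periodinane, NaHCO3, CH2Cl2, 0 to 23 °C; used without storage
Reagents that add atoms: none
Why: Buffered Dess–Martin oxidation converts the primary alcohol to the aldehyde under neutral conditions that should leave the epoxide and the C5 stereocentre intact.

Step 4
Reactants: 6 (S)-4-benzyloxazolidin-2-one; 7 4-tert-butoxy-4-oxobutanoic acid
Product: 8 tert-butyl 4-[(4S)-4-benzyl-2-oxo-1,3-oxazolidin-3-yl]-4-oxobutanoate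
Conditions: 7, t-BuCOCl, Et3N, THF, −20 °C; then 6, LiCl, 23 °C
Reagents that add atoms: none
Why: N-acylation of the oxazolidinone through the pivaloyl mixed anhydride is a standard auxiliary loading that forms no stereocentre.

Step 5
Reactants: 5 (2R,3S)-3-(3-chloropropyl)-3-methyloxirane-2-carbaldehyde; 8 tert-butyl 4-[(4S)-4-benzyl-2-oxo-1,3-oxazolidin-3-yl]-4-oxobutanoate
Product: 9 tert-butyl (3S,4S)-3-{[(4S)-4-benzyl-2-oxo-1,3-oxazolidin-3-yl]carbonyl}-4-[(2S,3S)-3-(3-chloropropyl)-3-methyloxiran-2-yl]-4-hydroxybutanoate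
Conditions: 8, Bu2BOTf, i-Pr2NEt, CH2Cl2, −78 to 0 °C; then 5, −78 to −20 °C; pH 7 buffer, MeOH, H2O2, 0 °C
Reagents that add atoms: none
Why: Evans syn-aldol reaction, in which the Z boron enolate of the imide (enolised only at the imide α-carbon) adds through a chair transition state with the benzyl group blocking one enolate face, so the auxiliary should set C6 and C7 (both S, syn) and override the bias of the epoxy aldehyde.

Step 6
Reactants: 9 syn-aldol adduct
Product: 10 tert-butyl (3S,4S)-3-{[(4S)-4-benzyl-2-oxo-1,3-oxazolidin-3-yl]carbonyl}-4-[tert-butyl(dimethyl)silyloxy]-4-[(2S,3S)-3-(3-chloropropyl)-3-methyloxiran-2-yl]butanoate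
Conditions: TBSOTf, 2,6-lutidine, CH2Cl2, −78 to 0 °C
Reagents that add atoms: tert-butyldimethylsilyl triflate CC(C)(C)[Si](C)(C)OS(=O)(=O)C(F)(F)F
Why: Silylation with the silyl triflate and a hindered base protects the C6 hydroxyl, which must not lactonise onto C12 nor open the neighbouring epoxide later.

Step 7
Reactants: 10 silyl ether of the aldol adduct
Product: 11 tert-butyl (3R,4S)-4-[tert-butyl(dimethyl)silyloxy]-4-[(2S,3S)-3-(3-chloropropyl)-3-methyloxiran-2-yl]-3-(hydroxymethyl)butanoate
Conditions: LiBH4, MeOH (1 equiv), THF, 0 °C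
Reagents that add atoms: none
Why: Reductive removal of the oxazolidinone with LiBH4 is chemoselective for the imide over the tert-butyl ester (a γ-hydroxy tert-butyl ester does not lactonise under these conditions) and returns auxiliary 6.

Step 8
Reactants: 11 primary alcohol
Product: 12 tert-butyl (3S,4S)-4-[tert-butyl(dimethyl)silyloxy]-4-[(2S,3S)-3-(3-chloropropyl)-3-methyloxiran-2-yl]-3-formylbutanoate
Conditions: Dess–Martin periodinane, NaHCO3, CH2Cl2, 0 °C; used at once
Reagents that add atoms: none
Why: Buffered Dess–Martin oxidation gives the α-branched aldehyde (C8) without acid that could cyclise the alcohol onto the epoxide or epimerise C7.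

Step 9
Reactants: 12 aldehyde; 13 propyne
Product: 16 tert-butyl (3R,4S)-4-[tert-butyl(dimethyl)silyloxy]-4-[(2S,3S)-3-(3-chloropropyl)-3-methyloxiran-2-yl]-3-[(1S,2E)-1-hydroxybut-2-enyl]butanoate, via (E)-dicyclohexyl(prop-1-enyl)borane 14 (not isolated), via (E)-methyl(prop-1-enyl)zinc 15 (not isolated)
Conditions: 13, Cy2BH, toluene, 0 to 23 °C; Me2Zn, −78 °C; (−)-MIB (5 mol%), then 12, −30 to 0 °C; aq. NH4Cl
Reagents that add atoms: none
Why: Catalytic asymmetric alkenylzinc addition (alkyne hydroboration, boron-to-zinc exchange, amino alcohol ligand), in which (−)-MIB directs the E-propenyl group to the Si face of the aldehyde to set C8 (1S here, 8R in the target), the same sense as Felkin attack on this α-branched aldehyde.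

Step 10
Reactants: 16 allylic alcohol
Product: 17 (4R,5S)-4-{(S)-[tert-butyl(dimethyl)silyloxy][(2S,3S)-3-(3-chloropropyl)-3-methyloxiran-2-yl]methyl}-5-[(E)-prop-1-enyl]oxolan-2-one
Conditions: KOt-Bu (0.2 equiv), THF, −20 to 0 °C
Reagents that add atoms: none
Why: Alkoxide-initiated lactonisation (5-exo-trig transesterification, with the expelled tert-butoxide carrying the chain) should be faster than attack of the C8 alkoxide on the hindered 4,5-epoxide and closes the trans-fused γ-lactone without touching a stereocentre.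

Step 11
Reactants: 17 propenyl lactone
Product: 18 (4R,5R)-4-{(S)-[tert-butyl(dimethyl)silyloxy][(2S,3S)-3-(3-chloropropyl)-3-methyloxiran-2-yl]methyl}-5-[(2S,3R)-3-methyloxiran-2-yl]oxolan-2-one
Conditions: Shi ketone (D-fructose-derived, 0.3 equiv), Oxone (2KHSO5·KHSO4·K2SO4), K2CO3, Bu4NHSO4, Na2B4O7 buffer, MeCN–(MeO)2CH2–H2O, 0 °C
Reagents that add atoms: potassium peroxymonosulfate [K+].OOS(=O)(=O)[O-]
Why: Shi epoxidation of the only olefin, an E-disubstituted one, by the chiral dioxirane through a spiro transition state; the D-fructose-derived ketone should give the trans-epoxide of the same sense as the (R,R)-epoxides of simple E-alkenes, which sets C9.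

Step 12
Reactants: 18 bis-epoxide lactone
Product: 19 S-[(1R,2S)-1-hydroxy-1-[(2R,3R)-3-{(S)-[tert-butyl(dimethyl)silyloxy][(2S,3S)-3-(3-chloropropyl)-3-methyloxiran-2-yl]methyl}-5-oxooxolan-2-yl]propan-2-yl] ethanethioate
Conditions: CH3C(O)SH (3 equiv), 2,6-lutidine (0.3 equiv), toluene, 40 °C
Reagents that add atoms: thioacetic acid CC(=O)S
Why: SN2 opening of the disubstituted epoxide by the thioacid at C10 (the carbon remote from the branched, oxygen-bearing C8) with inversion leaves the C9 hydroxyl in the target configuration; the non-basic medium should spare the primary chloride and the hindered trisubstituted epoxide and suppress S-to-O acetyl shift.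

Step 13
Reactants: 19 hydroxy thioacetate
Product: 20 triethylsilyl ether of 19 (C9–OSiEt3)
Conditions: Et3SiOTf, 2,6-lutidine, CH2Cl2, −78 °C
Reagents that add atoms: triethylsilyl triflate CC[Si](CC)(CC)OS(=O)(=O)C(F)(F)F
Why: Silylation of the C9 hydroxyl prevents acyl migration and gives a β-substituent that is a poor leaving group for the later sulfone chemistry, and it is orthogonal to the C6 silyl ether.

Step 14
Reactants: 20 silylated thioacetate
Product: 22 eleven-membered cyclic sulfide (S between C1 and C10), via thiol 21 (not isolated)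
Conditions: N2H4·H2O (1.1 equiv), DMF, 0 °C; then slow addition to Cs2CO3, NaI (0.5 equiv), degassed DMF, 45 °C, final 1 mM
Reagents that add atoms: none
Why: Hydrazinolysis frees the C10 thiol, and its caesium thiolate closes the thiacycle by intramolecular SN2 at the primary C1 chloride under high dilution (iodide catalysis), a standard macrocyclic sulfide synthesis that forms no stereocentre.

Step 15
Reactants: 22 cyclic sulfide
Product: 24 cyclic α-chloro sulfone (Cl on C1), via α-chloro sulfide 23 (not isolated)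
Conditions: NCS (1.05 equiv), CCl4, 23 °C; then mCPBA (2.3 equiv), NaHCO3, CH2Cl2, 0 °C
Reagents that add atoms: N-chlorosuccinimide O=C1CCC(=O)N1Cl; 3-chloroperoxybenzoic acid OOC(=O)c1cccc(Cl)c1
Why: α-Chlorination of the sulfide through the chlorosulfonium and thionium ion, expected at the less hindered C1 methylene, followed by oxidation to the sulfone installs the halogen before any base is used, so that the lactone enolate never meets a halogenating agent.

Step 16
Reactants: 24 cyclic α-chloro sulfone
Product: 26 (1(10)E)-4,5-epoxy-6-[tert-butyl(dimethyl)silyloxy]-9-(triethylsilyloxy)germacr-1(10)-en-12,8-olide, via thiirane 1,1-dioxide 25 (not isolated)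
Conditions: KOt-Bu (3 equiv), THF, −78 to 0 °C
Reagents that add atoms: none
Why: Ramberg–Bäcklund ring contraction: tert-butoxide removes the α'-proton at C10, the carbanion displaces chloride at C1 in a 1,3-elimination, and the thiirane 1,1-dioxide 25 loses SO2 in a stereospecific cheletropic step, so the eleven-membered thiacycle becomes the ten-membered carbocycle with the C1=C10 double bond in place. The closest known reaction type is the Ramberg–Bäcklund contraction of medium-ring α-halo sulfones to cycloalkenes, which has been used for trisubstituted olefins in lactone-bearing sesquiterpene carbocycles. The carbocycle closes in a 3-exo-tet mode (C10 carbanion on C1–Cl) inside the thiacycle, where both carbons are already held by sulfur, so no high dilution is needed. No stereocentre is created (C1 and C10 lose theirs); the geometry is set in the closure, where with excess KOt-Bu the α-chloro epimers and the C1–H of 25 can equilibrate, and the trans-fused thiirane dioxide, which keeps the C2 chain anti to the branched C9 carbon and syn only to the C14 methyl, should lead to the E olefin. The step needs 1,3-elimination to outrun E1cB loss of the C9 silyloxy group and any lactone enolate chemistry; this rests on the pre-installed chlorine, on silanolate being a poor leaving group at low temperature, on reversible lactone enolisation, and on the 4,5-epoxide being remote from both carbanion sites.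

Step 17
Reactants: 26 ten-membered E olefin lactone
Product: 29 α-methylene lactone (C6–OTBS, C9–OSiEt3), via Mannich base 27 (not isolated), via methiodide salt 28 (not isolated)
Conditions: LiN(i-Pr)2 (1.3 equiv), THF, −78 °C; CH2=NMe2+ I−, −78 to 23 °C; MeI, MeOH, 23 °C; aq. NaHCO3, EtOAc
Reagents that add atoms: Eschenmoser's salt C=[N+](C)C.[I-]
Why: Lactone α-methylenation by Mannich reaction of the lithium enolate with the iminium salt, N-methylation and E1cB loss of trimethylamine, a standard end-game for trans-fused γ-lactones that makes C11 sp2 and creates no stereocentre.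

Step 18
Reactants: 29 bis-silyl α-methylene lactone
Product: 30 C9 alcohol (C6–OTBS retained)
Conditions: HF·pyridine, pyridine, THF, 0 °C
Reagents that add atoms: none
Why: Buffered fluoride cleaves the triethylsilyl ether much faster than the bulkier tert-butyldimethylsilyl ether, which frees only the C9 hydroxyl.

Step 19
Reactants: 30 C9 alcohol
Product: 31 C9 isobutyrate (C6–OTBS)
Conditions: (i-PrCO)2O, Et3N, DMAP (0.2 equiv), CH2Cl2, 0 to 23 °C
Reagents that add atoms: isobutyric anhydride CC(C)C(=O)OC(=O)C(C)C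
Why: DMAP-catalysed acylation of the only free hydroxyl installs the isobutyrate at C9 with retention.

Step 20
Reactants: 31 C9 isobutyrate
Product: 32 CNP0220196.1 (target)
Conditions: HF·pyridine, THF, 0 to 23 °C
Reagents that add atoms: none
Why: Fluoride desilylation under mildly acidic, non-nucleophilic conditions should free the C6 hydroxyl without acyl migration, epoxide opening or conjugate addition to the methylene lactone.

**Compound list**

1 | 5-chloropent-1-yne | C#CCCCCl | starting material
2 | (E)-(5-chloro-2-methylpent-1-enyl)dimethylalane | C/C(CCCCl)=C\[Al](C)C | intermediate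
3 | (E)-6-chloro-3-methylhex-2-en-1-ol | OC/C=C(\C)CCCCl | intermediate
4 | [(2S,3S)-3-(3-chloropropyl)-3-methyloxiran-2-yl]methanol | OC[C@@H]1O[C@@]1(C)CCCCl | intermediate
5 | (2R,3S)-3-(3-chloropropyl)-3-methyloxirane-2-carbaldehyde | O=C[C@@H]1O[C@@]1(C)CCCCl | intermediate
6 | (S)-4-benzyloxazolidin-2-one | O=C1N[C@@H](Cc2ccccc2)CO1 | starting material
7 | 4-tert-butoxy-4-oxobutanoic acid | OC(=O)CCC(=O)OC(C)(C)C | starting material
8 | tert-butyl 4-[(4S)-4-benzyl-2-oxo-1,3-oxazolidin-3-yl]-4-oxobutanoate | O=C1OC[C@H](Cc2ccccc2)N1C(=O)CCC(=O)OC(C)(C)C | intermediate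
9 | syn-aldol adduct (3S,4S; C6–OH, C7) | CC(C)(C)OC(=O)C[C@H](C(=O)N1[C@@H](Cc2ccccc2)COC1=O)[C@H](O)[C@@H]1O[C@@]1(C)CCCCl | intermediate
10 | C6 tert-butyldimethylsilyl ether of 9 | CC(C)(C)OC(=O)C[C@H](C(=O)N1[C@@H](Cc2ccccc2)COC1=O)[C@H](O[Si](C)(C)C(C)(C)C)[C@@H]1O[C@@]1(C)CCCCl | intermediate
11 | tert-butyl (3R,4S)-4-silyloxy-4-oxiranyl-3-(hydroxymethyl)butanoate (C8 alcohol) | CC(C)(C)OC(=O)C[C@H](CO)[C@H](O[Si](C)(C)C(C)(C)C)[C@@H]1O[C@@]1(C)CCCCl | intermediate
12 | tert-butyl (3S,4S)-4-silyloxy-4-oxiranyl-3-formylbutanoate (C8 aldehyde) | CC(C)(C)OC(=O)C[C@H](C=O)[C@H](O[Si](C)(C)C(C)(C)C)[C@@H]1O[C@@]1(C)CCCCl | intermediate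
13 | propyne | CC#C | starting material
14 | (E)-dicyclohexyl(prop-1-enyl)borane | C/C=C/B(C1CCCCC1)C1CCCCC1 | intermediate
15 | (E)-methyl(prop-1-enyl)zinc | C/C=C/[Zn]C | intermediate
16 | allylic alcohol (3R,4S,1'S; E-propenyl carbinol at C8) | CC(C)(C)OC(=O)C[C@H]([C@@H](O)/C=C/C)[C@H](O[Si](C)(C)C(C)(C)C)[C@@H]1O[C@@]1(C)CCCCl | intermediate
17 | (4R,5S)-trans γ-lactone with 5-[(E)-prop-1-enyl] | C/C=C/[C@@H]1OC(=O)C[C@H]1[C@H](O[Si](C)(C)C(C)(C)C)[C@@H]1O[C@@]1(C)CCCCl | intermediate
18 | (4R,5R)-lactone with 5-[(2S,3R)-3-methyloxiran-2-yl] | C[C@H]1O[C@@H]1[C@@H]1OC(=O)C[C@H]1[C@H](O[Si](C)(C)C(C)(C)C)[C@@H]1O[C@@]1(C)CCCCl | intermediate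
19 | C9 alcohol, C10 thioacetate (9R,10S) | CC(=O)S[C@@H](C)[C@H](O)[C@@H]1OC(=O)C[C@H]1[C@H](O[Si](C)(C)C(C)(C)C)[C@@H]1O[C@@]1(C)CCCCl | intermediate
20 | C9 triethylsilyl ether of 19 | CC(=O)S[C@@H](C)[C@H](O[Si](CC)(CC)CC)[C@@H]1OC(=O)C[C@H]1[C@H](O[Si](C)(C)C(C)(C)C)[C@@H]1O[C@@]1(C)CCCCl | intermediate
21 | C10 thiol | S[C@@H](C)[C@H](O[Si](CC)(CC)CC)[C@@H]1OC(=O)C[C@H]1[C@H](O[Si](C)(C)C(C)(C)C)[C@@H]1O[C@@]1(C)CCCCl | intermediate
22 | eleven-membered cyclic sulfide (S between C1 and C10; 4S,5S,6S,7R,8R,9R,10S) | C[C@@H]1SCCC[C@]2(C)O[C@H]2[C@@H](O[Si](C)(C)C(C)(C)C)[C@@H]2CC(=O)O[C@H]2[C@H]1O[Si](CC)(CC)CC | intermediate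
23 | C1-chloro derivative of sulfide 22 (C1 epimers) | C[C@@H]1SC(Cl)CC[C@]2(C)O[C@H]2[C@@H](O[Si](C)(C)C(C)(C)C)[C@@H]2CC(=O)O[C@H]2[C@H]1O[Si](CC)(CC)CC | intermediate
24 | cyclic α-chloro sulfone (S,S-dioxide of 23) | C[C@@H]1S(=O)(=O)C(Cl)CC[C@]2(C)O[C@H]2[C@@H](O[Si](C)(C)C(C)(C)C)[C@@H]2CC(=O)O[C@H]2[C@H]1O[Si](CC)(CC)CC | intermediate
25 | trans-fused thiirane 1,1-dioxide across C1 and C10 (one of two faces shown) | C[C@@]12[C@H](S1(=O)=O)CC[C@]3(C)O[C@H]3[C@@H](O[Si](C)(C)C(C)(C)C)[C@@H]3CC(=O)O[C@H]3[C@H]2O[Si](CC)(CC)CC | intermediate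
26 | (1(10)E)-4,5-epoxy-6-(TBS-oxy)-9-(triethylsilyloxy)germacr-1(10)-en-12,8-olide (C4–C9 as in the target) | C1C(=O)O[C@@H]2[C@@H]1[C@H](O[Si](C)(C)C(C)(C)C)[C@@H]1O[C@@]1(C)CC/C=C(\C)[C@@H]2O[Si](CC)(CC)CC | intermediate
27 | C11 (dimethylamino)methyl derivative of 26 (C11 epimers) | CN(C)CC1C(=O)O[C@@H]2[C@@H]1[C@H](O[Si](C)(C)C(C)(C)C)[C@@H]1O[C@@]1(C)CC/C=C(\C)[C@@H]2O[Si](CC)(CC)CC | intermediate
28 | trimethylammonium iodide of 27 | C[N+](C)(C)CC1C(=O)O[C@@H]2[C@@H]1[C@H](O[Si](C)(C)C(C)(C)C)[C@@H]1O[C@@]1(C)CC/C=C(\C)[C@@H]2O[Si](CC)(CC)CC.[I-] | intermediate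
29 | α-methylene lactone, C6–OTBS, C9–OSiEt3 | C=C1C(=O)O[C@@H]2[C@@H]1[C@H](O[Si](C)(C)C(C)(C)C)[C@@H]1O[C@@]1(C)CC/C=C(\C)[C@@H]2O[Si](CC)(CC)CC | intermediate
30 | α-methylene lactone, C6–OTBS, C9–OH | C=C1C(=O)O[C@@H]2[C@@H]1[C@H](O[Si](C)(C)C(C)(C)C)[C@@H]1O[C@@]1(C)CC/C=C(\C)[C@@H]2O | intermediate
31 | C9 isobutyrate, C6–OTBS | C=C1C(=O)O[C@@H]2[C@@H]1[C@H](O[Si](C)(C)C(C)(C)C)[C@@H]1O[C@@]1(C)CC/C=C(\C)[C@@H]2OC(=O)C(C)C | intermediate
32 | CNP0220196.1 | C=C1C(=O)O[C@@H]2[C@@H]1[C@H](O)[C@@H]1O[C@@]1(C)CC/C=C(\C)[C@@H]2OC(=O)C(C)C | target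

**Step count**

Total steps: 20. Longest linear sequence: 19 (steps 1–3 and 5–20; step 4 prepares imide 8).

**Steps most likely to fail**

1. Step 16. What may go wrong: closure through the cis-fused thiirane dioxide, which gives the Z cyclodecene (the usual preference of medium rings), or E1cB loss of the C9 silanolate from the C10 carbanion. The fallback sets out from 24 and comes back at 26; it corrects the geometry after the contraction by a stereospecific olefin inversion instead of relying on the extrusion. The contraction of 24 is taken through to the (1(10)Z)-isomer of 26 F1. F1 is epoxidised at its only double bond (mCPBA, NaHCO3, CH2Cl2, 0 °C) to the 1,10-cis-epoxide F2. LiPPh2 (THF, −40 to 0 °C) opens F2 at the less hindered C1 with inversion to the C1-diphenylphosphino C10-alcohol F3; the 4,5-epoxide, whose C5 is shielded by the C6 silyl ether, should react more slowly. MeI then quaternises phosphorus, and syn elimination of the phosphine oxide from the betaine inverts the olefin and returns 26.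

2. Step 14. What may go wrong: intermolecular S-alkylation to oligomers, or attack of the C10 thiolate on the 4,5-epoxide (seven-membered ring) instead of closure at C1. The fallback sets out from 20 and comes back at 22; the ring is closed through a disulfide and then contracted by sulfur extrusion. KSC(O)CH3 and NaI in DMF displace the primary chloride to give the bis(thioacetate) F4. Hydrazine frees the dithiol F5. I2 with pyridine in CH2Cl2–MeOH at 1 mM closes the twelve-membered cyclic disulfide F6 from the neutral thiols. P(NEt2)3 in benzene at 60 °C removes one sulfur (the C10 thiolate displaces the thiophosphonium group at primary C1) and gives 22.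

3. Step 9. What may go wrong: poor facial selectivity at C8 if ligand control and the α-stereocentre do not reinforce, or epimerisation of the α-branched aldehyde at C7 before addition. The fallback sets out from 12 and comes back at 16; C8 is set by ketone reduction instead of carbonyl addition. (E)-Prop-1-enylmagnesium bromide (THF, −78 °C) gives 16 together with the C8 epimer of 16 F7. Dess–Martin oxidation of the mixture gives the enone F8. Reduction with (S)-2-methyl-CBS-oxazaborolidine and catecholborane (alkenyl as the larger carbonyl substituent) returns 16.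

**Further compounds**

F1 | step 16 | (1(10)Z)-isomer of 26 | C1C(=O)O[C@@H]2[C@@H]1[C@H](O[Si](C)(C)C(C)(C)C)[C@@H]1O[C@@]1(C)CC/C=C(/C)[C@@H]2O[Si](CC)(CC)CC
F2 | step 16 | 1,10-cis-epoxide of F1 (one face shown) | C1C(=O)O[C@@H]2[C@@H]1[C@H](O[Si](C)(C)C(C)(C)C)[C@@H]1O[C@@]1(C)CC[C@H]1O[C@@]1(C)[C@@H]2O[Si](CC)(CC)CC
F3 | step 16 | C1-diphenylphosphino C10-alcohol | C1C(=O)O[C@@H]2[C@@H]1[C@H](O[Si](C)(C)C(C)(C)C)[C@@H]1O[C@@]1(C)CC[C@H](P(c1ccccc1)c1ccccc1)[C@@](C)(O)[C@@H]2O[Si](CC)(CC)CC
F4 | step 14 | bis(thioacetate) (C1 and C10) | CC(=O)S[C@@H](C)[C@H](O[Si](CC)(CC)CC)[C@@H]1OC(=O)C[C@H]1[C@H](O[Si](C)(C)C(C)(C)C)[C@@H]1O[C@@]1(C)CCCSC(C)=O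
F5 | step 14 | dithiol (C1 and C10) | S[C@@H](C)[C@H](O[Si](CC)(CC)CC)[C@@H]1OC(=O)C[C@H]1[C@H](O[Si](C)(C)C(C)(C)C)[C@@H]1O[C@@]1(C)CCCS
F6 | step 14 | twelve-membered cyclic disulfide | C[C@@H]1SSCCC[C@]2(C)O[C@H]2[C@@H](O[Si](C)(C)C(C)(C)C)[C@@H]2CC(=O)O[C@H]2[C@H]1O[Si](CC)(CC)CC
F7 | step 9 | C8 epimer of 16 | CC(C)(C)OC(=O)C[C@H]([C@H](O)/C=C/C)[C@H](O[Si](C)(C)C(C)(C)C)[C@@H]1O[C@@]1(C)CCCCl
F8 | step 9 | C8 enone | CC(C)(C)OC(=O)C[C@H](C(=O)/C=C/C)[C@H](O[Si](C)(C)C(C)(C)C)[C@@H]1O[C@@]1(C)CCCCl
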